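## Retrosynthetic overview

1. The 16-membered lactone is closed last, by acylating the C15 tertiary alcohol of a seco-acid; only silyl removal follows.
2. The C10 and C14 bromohydrins come from SN2 bromide opening of a (10S,11S),(14S)-bis-epoxide (Shi epoxidation of the E-diene). The exo-methylene comes from a C3 ketone and C6–Br from an axial C6–OH by inversion.
3. The C7 quaternary centre comes from two successive α-alkylations (MeI, then homogeranyl iodide anti to C2) of an enone whose only enolisable carbon is C7.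
4. The C1–C2 bond and the first stereocentre come from an enantioselective, desymmetrising Cu-catalysed conjugate addition of the arylmethyl-zinc reagent to 4,4-dimethoxycyclohexa-2,5-dienone, itself made by oxidative dearomatisation of 4-methoxyphenol.
5. Ring order: the carbocycle is the dearomatised 4-methoxyphenol ring (C6=O becomes C6–Br, C3 ketal becomes C3=CH2); the benzoate ring is bought; the oxiranes are transient; the macrolactone is last.

Assumption: diterpene numbering is used throughout (C1 = ArCH2, C2–C7 = carbocycle, C3 bears the exo-methylene, C8–C15 = side chain). On that numbering the target SMILES is (2R,6S,7S,10R,11S,14R). Ar = 5-(allyloxycarbonyl)-2-[(triisopropylsilyl)oxy]phenyl.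

## Route

**Step 1**
Reactants: 1, 4-methoxyphenol
Product: 2, 4,4-dimethoxycyclohexa-2,5-dien-1-one
Conditions: PhI(OAc)2, MeOH, 0 °C → rt
Reagents that add atoms: methanol, CO
Why: Oxidative dearomatisation of a phenol with an aryl-λ3-iodane; MeOH traps the phenoxenium para to give the achiral, C2v-symmetric quinone monoketal (C=O = future C6, ketal = future C3), with no stereocentre.

**Step 2**
Reactants: 3, 4-hydroxy-3-methylbenzoic acid
Product: 4, allyl 3-methyl-4-[(triisopropylsilyl)oxy]benzoate
Conditions: allyl bromide, KHCO3, DMF, 25 °C; then imidazole, TIPSCl, 25 °C (one pot)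
Reagents that add atoms: allyl bromide, C=CCBr; triisopropylsilyl chloride, CC(C)[Si](Cl)(C(C)C)C(C)C
Why: Bicarbonate alkylates only the carboxylate (SN2 esterification), then the phenol is silylated; the allyl ester can later be removed without base and the aryl TIPS ether with fluoride.

**Step 3**
Reactants: 4, allyl 3-methyl-4-[(triisopropylsilyl)oxy]benzoate
Product: 5, allyl 3-(bromomethyl)-4-[(triisopropylsilyl)oxy]benzoate
Conditions: NBS, AIBN, PhCF3, 80 °C
Reagents that add atoms: N-bromosuccinimide, O=C1CCC(=O)N1Br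
Why: Wohl–Ziegler radical bromination of the only benzylic methyl; the ester-deactivated ring and the O-allyl CH2 are much less reactive.

**Step 4 (key step)**
Reactants: 2, 4,4-dimethoxycyclohexa-2,5-dien-1-one; 5, allyl 3-(bromomethyl)-4-[(triisopropylsilyl)oxy]benzoate
Product: 6, (S)-5-(ArCH2)-4,4-dimethoxycyclohex-2-en-1-one
Conditions: 5, Zn dust, LiCl, THF, 25 °C; Me3SiCH2Li, −30 °C (gives ArCH2ZnCH2SiMe3); then 2, Cu(OTf)2 (3 mol %), (R,S,S)-BINOL/bis(1-phenylethyl)amine phosphoramidite (6 mol %; antipode if needed to give (S)-6), PhMe, −30 °C; aq. NH4Cl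
Reagents that add atoms: none
Why: Proposed new method: the chiral Cu(I)–benzyl species π-complexes one of the two enantiotopic faces of an enone arm of 2, and oxidative addition at the β-carbon then reductive elimination forms C1–C2 and sets C2 (S here, R in the target after a CIP priority change); Me3SiCH2 is a non-transferable ligand on zinc. The closest known chemistry is the Cu/phosphoramidite desymmetrising conjugate addition of dialkylzincs to 4,4-dialkoxycyclohexadienones and racemic conjugate additions of ester-bearing benzylic zinc–copper reagents.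

**Step 5**
Reactants: 6, (S)-5-(ArCH2)-4,4-dimethoxycyclohex-2-en-1-one
Product: 7, (5S,6S)-5-(ArCH2)-4,4-dimethoxy-6-methylcyclohex-2-en-1-one (trans, major)
Conditions: LiHMDS, THF, −78 °C; MeI, −78 → −40 °C
Reagents that add atoms: iodomethane, CI
Why: Kinetic enolate alkylation; C7 is the only enolisable carbon (C5 is vinylic, C3 is a ketal), MeI enters anti to the C2 benzyl group, and this centre is re-enolised in step 8.

**Step 6**
Reactants: 8, geranyl bromide [(2E)-1-bromo-3,7-dimethylocta-2,6-diene]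
Product: 9, homogeraniol [(3E)-4,8-dimethylnona-3,7-dien-1-ol]
Conditions: (i-PrO)Me2SiCH2MgCl, Li2CuCl4 (5 mol %), THF, −20 → 0 °C; then KF, KHCO3, 30 % H2O2, THF/MeOH, 25 °C
Reagents that add atoms: (isopropoxydimethylsilyl)methylmagnesium chloride, CC(C)O[Si](C)(C)C[Mg]Cl; hydrogen peroxide, OO
Why: Cu-catalysed (Kochi) SN2 coupling of the allylic bromide with the hydroxymethyl-anion equivalent keeps the E-alkene, and Tamao–Fleming oxidation converts C–Si to C–OH.

**Step 7**
Reactants: 9, homogeraniol
Product: 10, homogeranyl iodide [(3E)-1-iodo-4,8-dimethylnona-3,7-diene]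
Conditions: I2, PPh3, imidazole, CH2Cl2, 0 °C
Reagents that add atoms: iodine, II
Why: Appel-type (Garegg) iodination of a primary alcohol; no stereocentre is involved.

**Step 8**
Reactants: 7, (5S,6S)-5-(ArCH2)-4,4-dimethoxy-6-methylcyclohex-2-en-1-one; 10, homogeranyl iodide
Product: 11, (5S,6S)-5-(ArCH2)-6-[(3E)-4,8-dimethylnona-3,7-dienyl]-4,4-dimethoxy-6-methylcyclohex-2-en-1-one
Conditions: KHMDS, THF, −78 °C; 10, DMPU, −78 → −20 °C
Reagents that add atoms: none
Why: Stork–Danheiser-type alkylation of the regiodefined tetrasubstituted enolate; the pseudoaxial C2 benzyl group (A1,2 strain with C7–Me) blocks one face, so the chain enters anti to it and C7 is set with chain trans and methyl cis to the benzyl group.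

**Step 9**
Reactants: 11, the enone from step 8
Product: 12, (2S,3S)-3-(ArCH2)-2-[(3E)-4,8-dimethylnona-3,7-dienyl]-4,4-dimethoxy-2-methylcyclohexan-1-one
Conditions: Cu(OAc)2·H2O (5 mol %), 1,2-bis(diphenylphosphino)benzene, (Me2SiH)2O, t-BuOH, PhMe, 25 °C
Reagents that add atoms: none
Why: Stryker-type CuH conjugate reduction is selective for the enone over the isolated trisubstituted alkenes and the esters; no stereocentre is formed.

**Step 10**
Reactants: 12, the ketone from step 9
Product: 13, allyl 3-{[(1S,2S,3R)-2-[(3E)-4,8-dimethylnona-3,7-dienyl]-3-hydroxy-6,6-dimethoxy-2-methylcyclohexyl]methyl}-4-(TIPSO)benzoate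
Conditions: L-Selectride, THF, −78 °C
Reagents that add atoms: none
Why: The bulky hydride attacks the α-quaternary cyclohexanone equatorially (chair with benzyl and chain equatorial, C7–Me axial), giving the axial C6–OH cis to the chain, as with 4,4-dimethyl-3-keto terpenoids.

**Step 11**
Reactants: 13, the axial alcohol from step 10
Product: 14, allyl 3-{[(1S,2S,3S)-3-bromo-2-[(3E)-4,8-dimethylnona-3,7-dienyl]-2-methyl-6-oxocyclohexyl]methyl}-4-(TIPSO)benzoate
Conditions: CBr4, P(n-Oct)3, 1-methylcyclohexene, PhMe, 70 °C; then 1 M HCl, THF, 25 °C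
Reagents that add atoms: carbon tetrabromide, BrC(Br)(Br)Br; water, O
Why: Appel bromination proceeds by SN2 inversion of the axial oxyphosphonium (trioctylphosphine and an HBr trap for the neopentyl-type centre), giving the equatorial (6S)-bromide cis to C7–Me; the acidic work-up hydrolyses the dimethyl ketal to the C3 ketone.

**Step 12**
Reactants: 14, the bromo ketone from step 11
Product: 15, allyl 3-{[(1R,2S,3S)-3-bromo-2-[(3E)-4,8-dimethylnona-3,7-dienyl]-2-methyl-6-methylidenecyclohexyl]methyl}-4-(TIPSO)benzoate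
Conditions: Zn, CH2Br2, TiCl4, THF/CH2Cl2, 0 → 25 °C
Reagents that add atoms: dibromomethane, BrCBr
Why: Takai–Lombardo methylenation is non-basic, so the γ-bromo ketone does not cyclise to a cyclopropane and C2 does not epimerise (the all-equatorial C2 epimer is in any case the stable one); esters are untouched.

**Step 13**
Reactants: 15, the triene from step 12
Product: 16, bis-epoxide with (2S,3S)- and (2S)-oxiranes at C10/C11 and C14/C15
Conditions: ent-Shi ketone (L-fructose-derived, 0.5 equiv), Oxone, K2CO3, Bu4NHSO4, MeCN/DMM/buffer pH 10, −5 °C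
Reagents that add atoms: potassium peroxymonosulfate (Oxone), OOS(=O)(=O)[O-].[K+]
Why: Shi asymmetric epoxidation via the chiral dioxirane (spiro transition state) gives the (S,S)- and (S)-epoxides of the two trisubstituted alkenes, setting C10, C11 and C14; the 1,1-disubstituted exo-methylene and the allyl ester alkene react much more slowly.

**Step 14**
Reactants: 16, the bis-epoxide from step 13
Product: 17, allyl 3-{[(1R,2S,3S)-3-bromo-2-[(3R,4S,7R)-3,7-dibromo-4,8-dihydroxy-4,8-dimethylnonyl]-2-methyl-6-methylidenecyclohexyl]methyl}-4-(TIPSO)benzoate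
Conditions: Li2NiBr4, THF, 0 → 25 °C; aq. NH4Cl
Reagents that add atoms: dilithium tetrabromonickelate(II), [Li+].[Li+].Br[Ni-2](Br)(Br)Br
Why: The soft bromide source opens each trisubstituted epoxide by SN2 at the secondary carbon with inversion (C10 and C14 become R) and leaves the tertiary C–O bonds (C11 S, C15) intact.

**Step 15**
Reactants: 17, the bis-bromohydrin allyl ester from step 14
Product: 18, 3-{[(1R,2S,3S)-3-bromo-2-[(3R,4S,7R)-3,7-dibromo-4,8-dihydroxy-4,8-dimethylnonyl]-2-methyl-6-methylidenecyclohexyl]methyl}-4-(TIPSO)benzoic acid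
Conditions: Pd(PPh3)4 (5 mol %), PhSiH3, CH2Cl2, 25 °C
Reagents that add atoms: none
Why: Tsuji–Trost deallylation is neutral, so the base-sensitive bromohydrins, the secondary bromides and the aryl silyl ether survive.

**Step 16**
Reactants: 18, the seco-acid from step 15
Product: 19, O-TIPS-bromophycolide H
Conditions: MNBA, DMAP, Et3N, PhMe (1 mM, syringe pump), 25 → 50 °C
Reagents that add atoms: none
Why: Shiina macrolactonisation through the mixed anhydride and acyl-DMAP; the dimethylcarbinol C15–OH is the less hindered tertiary alcohol and gives the 16-membered ring, whereas C11–OH would need a strained 12-membered meta-cyclophane; no stereocentre changes.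

**Step 17**
Reactants: 19, O-TIPS-bromophycolide H
Product: 20, bromophycolide H
Conditions: HF·pyridine, THF, 0 °C
Reagents that add atoms: none
Why: Mildly acidic fluoride cleaves the aryl silyl ether without forming epoxides from the bromohydrins or cleaving the tertiary benzoate.

## Compound list

1 | 4-methoxyphenol | COc1ccc(O)cc1 | starting material
2 | 4,4-dimethoxycyclohexa-2,5-dien-1-one | COC1(OC)C=CC(=O)C=C1 | intermediate
3 | 4-hydroxy-3-methylbenzoic acid | Cc1cc(ccc1O)C(=O)O | starting material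
4 | allyl 3-methyl-4-[(triisopropylsilyl)oxy]benzoate | Cc1cc(ccc1O[Si](C(C)C)(C(C)C)C(C)C)C(=O)OCC=C | intermediate
5 | allyl 3-(bromomethyl)-4-[(triisopropylsilyl)oxy]benzoate | BrCc1cc(ccc1O[Si](C(C)C)(C(C)C)C(C)C)C(=O)OCC=C | intermediate
6 | allyl 3-{[(1S)-2,2-dimethoxy-5-oxocyclohex-3-en-1-yl]methyl}-4-[(triisopropylsilyl)oxy]benzoate | [C@@H]1(Cc2cc(ccc2O[Si](C(C)C)(C(C)C)C(C)C)C(=O)OCC=C)C(OC)(OC)C=CC(=O)C1 | intermediate
7 | allyl 3-{[(1S,6S)-2,2-dimethoxy-6-methyl-5-oxocyclohex-3-en-1-yl]methyl}-4-[(triisopropylsilyl)oxy]benzoate (trans, major; the methyl-bearing centre is re-enolised in step 8) | [C@@H]1(Cc2cc(ccc2O[Si](C(C)C)(C(C)C)C(C)C)C(=O)OCC=C)C(OC)(OC)C=CC(=O)[C@H]1C | intermediate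
8 | geranyl bromide, (2E)-1-bromo-3,7-dimethylocta-2,6-diene | CC(C)=CCC/C(C)=C/CBr | starting material
9 | homogeraniol, (3E)-4,8-dimethylnona-3,7-dien-1-ol | CC(C)=CCC/C(C)=C/CCO | intermediate
10 | homogeranyl iodide, (3E)-1-iodo-4,8-dimethylnona-3,7-diene | CC(C)=CCC/C(C)=C/CCI | intermediate
11 | allyl 3-{[(1S,6S)-6-[(3E)-4,8-dimethylnona-3,7-dien-1-yl]-2,2-dimethoxy-6-methyl-5-oxocyclohex-3-en-1-yl]methyl}-4-[(triisopropylsilyl)oxy]benzoate | [C@@H]1(Cc2cc(ccc2O[Si](C(C)C)(C(C)C)C(C)C)C(=O)OCC=C)C(OC)(OC)C=CC(=O)[C@@]1(C)CC/C=C(\C)CCC=C(C)C | intermediate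
12 | allyl 3-{[(1S,2S)-2-[(3E)-4,8-dimethylnona-3,7-dien-1-yl]-6,6-dimethoxy-2-methyl-3-oxocyclohexyl]methyl}-4-[(triisopropylsilyl)oxy]benzoate | [C@@H]1(Cc2cc(ccc2O[Si](C(C)C)(C(C)C)C(C)C)C(=O)OCC=C)C(OC)(OC)CCC(=O)[C@@]1(C)CC/C=C(\C)CCC=C(C)C | intermediate
13 | allyl 3-{[(1S,2S,3R)-2-[(3E)-4,8-dimethylnona-3,7-dien-1-yl]-3-hydroxy-6,6-dimethoxy-2-methylcyclohexyl]methyl}-4-[(triisopropylsilyl)oxy]benzoate | [C@@H]1(Cc2cc(ccc2O[Si](C(C)C)(C(C)C)C(C)C)C(=O)OCC=C)C(OC)(OC)CC[C@@H](O)[C@@]1(C)CC/C=C(\C)CCC=C(C)C | intermediate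
14 | allyl 3-{[(1S,2S,3S)-3-bromo-2-[(3E)-4,8-dimethylnona-3,7-dien-1-yl]-2-methyl-6-oxocyclohexyl]methyl}-4-[(triisopropylsilyl)oxy]benzoate | [C@@H]1(Cc2cc(ccc2O[Si](C(C)C)(C(C)C)C(C)C)C(=O)OCC=C)C(=O)CC[C@H](Br)[C@@]1(C)CC/C=C(\C)CCC=C(C)C | intermediate
15 | allyl 3-{[(1R,2S,3S)-3-bromo-2-[(3E)-4,8-dimethylnona-3,7-dien-1-yl]-2-methyl-6-methylidenecyclohexyl]methyl}-4-[(triisopropylsilyl)oxy]benzoate | [C@@H]1(Cc2cc(ccc2O[Si](C(C)C)(C(C)C)C(C)C)C(=O)OCC=C)C(=C)CC[C@H](Br)[C@@]1(C)CC/C=C(\C)CCC=C(C)C | intermediate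
16 | allyl 3-{[(1R,2S,3S)-3-bromo-2-(2-{(2S,3S)-3-[2-((2S)-3,3-dimethyloxiran-2-yl)ethyl]-3-methyloxiran-2-yl}ethyl)-2-methyl-6-methylidenecyclohexyl]methyl}-4-[(triisopropylsilyl)oxy]benzoate | [C@@H]1(Cc2cc(ccc2O[Si](C(C)C)(C(C)C)C(C)C)C(=O)OCC=C)C(=C)CC[C@H](Br)[C@@]1(C)CC[C@@H]3O[C@@]3(C)CC[C@@H]3OC3(C)C | intermediate
17 | allyl 3-{[(1R,2S,3S)-3-bromo-2-[(3R,4S,7R)-3,7-dibromo-4,8-dihydroxy-4,8-dimethylnonyl]-2-methyl-6-methylidenecyclohexyl]methyl}-4-[(triisopropylsilyl)oxy]benzoate | [C@@H]1(Cc2cc(ccc2O[Si](C(C)C)(C(C)C)C(C)C)C(=O)OCC=C)C(=C)CC[C@H](Br)[C@@]1(C)CC[C@@H](Br)[C@@](C)(O)CC[C@@H](Br)C(C)(C)O | intermediate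
18 | 3-{[(1R,2S,3S)-3-bromo-2-[(3R,4S,7R)-3,7-dibromo-4,8-dihydroxy-4,8-dimethylnonyl]-2-methyl-6-methylidenecyclohexyl]methyl}-4-[(triisopropylsilyl)oxy]benzoic acid | [C@@H]1(Cc2cc(ccc2O[Si](C(C)C)(C(C)C)C(C)C)C(=O)O)C(=C)CC[C@H](Br)[C@@]1(C)CC[C@@H](Br)[C@@](C)(O)CC[C@@H](Br)C(C)(C)O | intermediate
19 | O-triisopropylsilyl bromophycolide H (16-membered lactone; 2R,6S,7S,10R,11S,14R) | C=C1CC[C@H](Br)[C@@]2(C)CC[C@@H](Br)[C@@](C)(O)CC[C@@H](Br)C(C)(C)OC(=O)c3ccc(O[Si](C(C)C)(C(C)C)C(C)C)c(c3)C[C@H]12 | intermediate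
20 | bromophycolide H | C=C1CC[C@H](Br)[C@@]2(C)CC[C@@H](Br)[C@@](C)(O)CC[C@@H](Br)C(C)(C)OC(=O)c3ccc(O)c(c3)C[C@H]12 | target

## Summary

Total step count: 17 (steps 2, 6 and 11 are each run as one pot with two stages).

Longest linear sequence: 14 steps (3 → 4 → 5 → 6 → 7 → 11 → 12 → 13 → 14 → 15 → 16 → 17 → 18 → 19 → 20).

Three steps most likely to fail, each with a fallback that changes the approach:

- **Step 4, desymmetrising benzyl conjugate addition** (benzyl transfer or ee may be poor). Fallback: set the first stereocentre by a chiral-base Kornblum–DeLaMare desymmetrisation of the 1,3-cyclohexadiene/O2 endoperoxide to (R)-4-silyloxycyclohex-2-enone. Then add the homogeranyl cuprate, re-oxidise (Saegusa), add Me2CuLi anti to the silyloxy group, and trap the enolate with bromide 5, so that C2 is the nucleophile and 5 the electrophile; the C3 ketone of this product is methylenated directly (no ketal) and the C6 silyl ether is cleaved to the free alcohol before the C6 bromination.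
- **Step 11, SN2 bromination at the neopentyl-type C6** (E2 or rearrangement may compete). Fallback: do not substitute at C6; instead form C6–Br together with the C2–C7 bond by a bromonium-initiated cation–olefin cyclisation (for example with BDSB) of an acyclic (6E)-alkene onto a C2=C3 silyl enol ether. The chair transition state gives the same 2,6,7-triad and delivers bromo ketone 14 directly.
- **Step 16, macrolactonisation onto the tertiary C15–OH** (slow acylation; epoxide re-formation). Fallback: reverse the polarity of ring closure by activating the alcohol rather than the acid. Ionising C15–OH of 18 with anchimeric assistance from the C14 bromide gives a configurationally defined bromonium ion, which the carboxylate opens at C15 with C14 retained (a biomimetic bromonium-capture lactonisation).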